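**Retrosynthetic overview**
1. Target ⇐ 8‑O‑methyl ether 19 by chelation‑controlled BCl3 demethylation; the α‑hydroxy ketone of 19 ⇐ β‑nitro alcohol 16 by a reductive Nef reaction.
2. Key disconnection C5′–C6′: the nitronate of nitroalkane 14 (its carbon becomes the ketone carbon, so it acts as an acyl anion equivalent) adds to octanal in a catalytic asymmetric nitroaldol reaction that sets C6′ (R) on the complete lactone.
3. Nitroalkane 14 ⇐ primary chloride 12 (iodide, then nitrite).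
4. Lactone ring (the only ring formed; the benzene ring is bought): ortho‑metalated 2,4‑dimethoxybenzamide 3 opens epoxide 8 at CH2, then acid lactonisation; C3 (R) comes from the epoxide.
5. Epoxide 8 ⇐ (R)‑epichlorohydrin + 4‑chlorobutyl Grignard reagent.

Assumption: in step 5 the antipode of the indabox ligand that gives the (6R)‑carbinol is used (both antipodes are sold; I could not fix the sense from memory, so it is confirmed by Mosher ester analysis of 16).

**Step 1**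
Reactants: 1 2,4‑dimethoxybenzoyl chloride; 2 diethylamine
Product: 3 N,N‑diethyl‑2,4‑dimethoxybenzamide
Conditions: Et2NH (1.2 equiv), 2 M aq NaOH, CH2Cl2, 0 °C → rt
Reagents that add atoms: none
Why: Schotten–Baumann N‑acylation of a secondary amine by an aroyl chloride is fast and clean and installs the CONEt2 group that directs the later metalation; no stereocenter is involved.

**Step 2**
Reactants: 4 1‑bromo‑4‑chlorobutane; 5 (R)‑epichlorohydrin
Product: 8 (R)‑2‑(5‑chloropentyl)oxirane, via 4‑chlorobutylmagnesium bromide 6 (not isolated), via (R)‑1,7‑dichloroheptan‑2‑ol 7 (not isolated)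
Conditions: 4 (1.2 equiv), Mg, THF, 20 °C; 5, CuI (5 mol %), −40 → −20 °C; H2O; then NaOH, Et2O/H2O, rt
Reagents that add atoms: none
Why: Mg inserts selectively into C–Br, the copper‑catalysed Grignard opening of the epoxide occurs at the unsubstituted CH2, and Williamson closure of the chlorohydrin takes place at the CH2Cl carbon, so the C–O stereocenter of 5 is never touched and is retained as (R).

**Step 3**
Reactants: 3 N,N‑diethyl‑2,4‑dimethoxybenzamide; 8 (R)‑2‑(5‑chloropentyl)oxirane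
Product: 12 (3R)‑3‑(5‑chloropentyl)‑6,8‑dimethoxyisochroman‑1‑one, via aryllithium 9 (not isolated), via arylmagnesium bromide 10 (not isolated), via hydroxy amide 11 (not isolated)
Conditions: 3 (1.3 equiv), s‑BuLi, TMEDA, THF, −78 °C; MgBr2·OEt2, −78 → −40 °C; 8, CuI (10 mol %), −40 → 0 °C; H2O; then TsOH·H2O, PhMe, 110 °C
Reagents that add atoms: none
Why: Directed ortho‑metalation at C6 (CONEt2 outranks OMe as director), copper‑catalysed aryl Grignard opening of the terminal epoxide at CH2, and acid‑promoted lactonisation of the δ‑hydroxy amide with loss of Et2NH form the isochromanone ring, with C3 (R) carried over unchanged from 8.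

**Step 4**
Reactants: 12 (3R)‑3‑(5‑chloropentyl)‑6,8‑dimethoxyisochroman‑1‑one
Product: 14 (3R)‑6,8‑dimethoxy‑3‑(5‑nitropentyl)isochroman‑1‑one, via iodide 13 (not isolated)
Conditions: NaI, acetone, 56 °C; solvent switch; NaNO2, urea, DMF, 0 °C → rt
Reagents that add atoms: sodium nitrite, [Na+].[O-]N=O
Why: Finkelstein exchange followed by Kornblum SN2 displacement with nitrite (N‑alkylation dominant for a primary iodide in DMF) gives the primary nitroalkane without affecting the lactone or C3.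

**Step 5**
Reactants: 14 (3R)‑6,8‑dimethoxy‑3‑(5‑nitropentyl)isochroman‑1‑one; 15 octanal
Product: 16 (3R)‑3‑[(6R)‑6‑hydroxy‑5‑nitrotridecyl]‑6,8‑dimethoxyisochroman‑1‑one (both epimers at the nitro carbon)
Conditions: 15 (4 equiv), Cu(OAc)2·H2O (10 mol %), 2,2′‑methylenebis(3a,8a‑dihydro‑8H‑indeno[1,2‑d]oxazole) (indabox, 11 mol %), EtOH/THF, rt, 72 h
Reagents that add atoms: none
Why: Catalytic asymmetric Henry (nitroaldol) reaction in which the copper‑bound nitronate of 14, an acyl anion equivalent for the future C5′ ketone, adds to one face of the ligand‑bound aldehyde so that the catalyst sets C6′ as (R) (this catalyst class is known to give high ee with unbranched aliphatic aldehydes), while the configuration at the nitro carbon is irrelevant because step 6 destroys it.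

**Step 6**
Reactants: 16 (3R)‑3‑[(6R)‑6‑hydroxy‑5‑nitrotridecyl]‑6,8‑dimethoxyisochroman‑1‑one
Product: 19 (3R)‑3‑[(6R)‑6‑hydroxy‑5‑oxotridecyl]‑6,8‑dimethoxyisochroman‑1‑one, via oxime 17 (not isolated), via imine 18 (not isolated)
Conditions: TiCl3 (20% in aq HCl, 5 equiv), DME/H2O, rt, 24 h
Reagents that add atoms: water, O
Why: McMurry reductive Nef reaction, in which trivalent titanium reduces the nitro group through the oxime to the N–H imine that hydrolyses in the acidic medium; with no base present the β‑nitro alcohol cannot undergo retro‑Henry cleavage, C6′ is not epimerised, and both nitro epimers converge on one ketone.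

**Step 7**
Reactants: 19 (3R)‑3‑[(6R)‑6‑hydroxy‑5‑oxotridecyl]‑6,8‑dimethoxyisochroman‑1‑one
Product: 21 (3R)‑8‑hydroxy‑3‑[(6R)‑6‑hydroxy‑5‑oxotridecyl]‑6‑methoxyisochroman‑1‑one, via bis(dichloroboryl) ester 20 (not isolated)
Conditions: BCl3 (3.5 equiv), CH2Cl2, −78 → 0 °C; then H2O, 0 °C
Reagents that add atoms: none
Why: Chelation‑controlled Lewis acid ether cleavage, in which BCl3 bound to the lactone carbonyl removes only the peri 8‑O‑methyl group, leaving the 6‑OMe group and both stereocenters untouched.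

**Compound list**
1 | 2,4‑dimethoxybenzoyl chloride | COc1ccc(C(=O)Cl)c(OC)c1 | starting material
2 | diethylamine | CCNCC | starting material
3 | N,N‑diethyl‑2,4‑dimethoxybenzamide | CCN(CC)C(=O)c1ccc(OC)cc1OC | intermediate
4 | 1‑bromo‑4‑chlorobutane | ClCCCCBr | starting material
5 | (R)‑epichlorohydrin | ClC[C@H]1CO1 | starting material
6 | 4‑chlorobutylmagnesium bromide | ClCCCC[Mg]Br | intermediate (not isolated)
7 | (R)‑1,7‑dichloroheptan‑2‑ol | ClC[C@H](O)CCCCCCl | intermediate (not isolated)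
8 | (R)‑2‑(5‑chloropentyl)oxirane | ClCCCCC[C@@H]1CO1 | intermediate
9 | [2‑(diethylcarbamoyl)‑3,5‑dimethoxyphenyl]lithium | CCN(CC)C(=O)c1c([Li])cc(OC)cc1OC | intermediate (not isolated)
10 | [2‑(diethylcarbamoyl)‑3,5‑dimethoxyphenyl]magnesium bromide | CCN(CC)C(=O)c1c([Mg]Br)cc(OC)cc1OC | intermediate (not isolated)
11 | 2‑[(2R)‑7‑chloro‑2‑hydroxyheptyl]‑N,N‑diethyl‑4,6‑dimethoxybenzamide | CCN(CC)C(=O)c1c(C[C@H](O)CCCCCCl)cc(OC)cc1OC | intermediate (not isolated)
12 | (3R)‑3‑(5‑chloropentyl)‑6,8‑dimethoxyisochroman‑1‑one | ClCCCCC[C@@H]1Cc2cc(OC)cc(OC)c2C(=O)O1 | intermediate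
13 | (3R)‑3‑(5‑iodopentyl)‑6,8‑dimethoxyisochroman‑1‑one | ICCCCC[C@@H]1Cc2cc(OC)cc(OC)c2C(=O)O1 | intermediate (not isolated)
14 | (3R)‑6,8‑dimethoxy‑3‑(5‑nitropentyl)isochroman‑1‑one | [O-][N+](=O)CCCCC[C@@H]1Cc2cc(OC)cc(OC)c2C(=O)O1 | intermediate
15 | octanal | CCCCCCCC=O | starting material
16 | (3R)‑3‑[(6R)‑6‑hydroxy‑5‑nitrotridecyl]‑6,8‑dimethoxyisochroman‑1‑one (both epimers at the nitro carbon) | CCCCCCC[C@@H](O)C(CCCC[C@@H]1Cc2cc(OC)cc(OC)c2C(=O)O1)[N+](=O)[O-] | intermediate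
17 | (3R)‑3‑[(6R)‑6‑hydroxy‑5‑(hydroxyimino)tridecyl]‑6,8‑dimethoxyisochroman‑1‑one | CCCCCCC[C@@H](O)C(=NO)CCCC[C@@H]1Cc2cc(OC)cc(OC)c2C(=O)O1 | intermediate (not isolated)
18 | (3R)‑3‑[(6R)‑6‑hydroxy‑5‑iminotridecyl]‑6,8‑dimethoxyisochroman‑1‑one | CCCCCCC[C@@H](O)C(=N)CCCC[C@@H]1Cc2cc(OC)cc(OC)c2C(=O)O1 | intermediate (not isolated)
19 | (3R)‑3‑[(6R)‑6‑hydroxy‑5‑oxotridecyl]‑6,8‑dimethoxyisochroman‑1‑one | CCCCCCC[C@@H](O)C(=O)CCCC[C@@H]1Cc2cc(OC)cc(OC)c2C(=O)O1 | intermediate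
20 | (3R)‑8‑(dichloroboryloxy)‑3‑[(6R)‑6‑(dichloroboryloxy)‑5‑oxotridecyl]‑6‑methoxyisochroman‑1‑one | CCCCCCC[C@@H](OB(Cl)Cl)C(=O)CCCC[C@@H]1Cc2cc(OC)cc(OB(Cl)Cl)c2C(=O)O1 | intermediate (not isolated)
21 | (3R)‑8‑hydroxy‑3‑[(6R)‑6‑hydroxy‑5‑oxotridecyl]‑6‑methoxyisochroman‑1‑one | CCCCCCC[C@@H](O)C(=O)CCCC[C@@H]1Cc2cc(OC)cc(O)c2C(=O)O1 | target

**Step count and risks**
Total steps: 7. Longest linear sequence: 6 (step 1 or step 2, then steps 3–7).

Most likely to fail, step 3 (regioselectivity of the metalation of 3 between C6 and C3, and aryl transfer to the epoxide). The fallback sets out from 8 and comes back at 12, building the lactone by electrophilic ring closure instead. Epoxide 8 is opened with commercial 3,5‑dimethoxyphenylmagnesium bromide (CuI cat., THF, −30 °C) to give (R)‑7‑chloro‑1‑(3,5‑dimethoxyphenyl)heptan‑2‑ol F1. Oxa‑Pictet–Spengler cyclisation with dimethoxymethane and BF3·OEt2 (CH2Cl2, 0 °C) closes the pyran ortho to the side chain (the two ortho positions are equivalent) to give (3R)‑3‑(5‑chloropentyl)‑6,8‑dimethoxyisochroman F2. Oxidation of its O–CH2–aryl carbon with KMnO4/CuSO4·5H2O (CH2Cl2, rt) gives lactone 12; step 1 is then not needed.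

Most likely to fail, step 5 (slow nitroaldol with the nitroalkane as limiting partner, face selectivity, retro‑Henry erosion). The fallback sets out from 12 and comes back at 19, bringing C6′ in already set on a dithiane acyl anion equivalent. 1,3‑Dithiane is lithiated (n‑BuLi, THF, −30 °C) to 2‑lithio‑1,3‑dithiane F3 and acylated with ethyl octanoate to 1‑(1,3‑dithian‑2‑yl)octan‑1‑one F4. Borane reduction catalysed by (S)‑1‑methyl‑3,3‑diphenyltetrahydro‑1H,3H‑pyrrolo[1,2‑c][1,3,2]oxazaborole (BH3·SMe2, THF) gives (R)‑1‑(1,3‑dithian‑2‑yl)octan‑1‑ol F5. Double deprotonation (n‑BuLi, 2.1 equiv, THF, −30 °C) gives dilithium (R)‑1‑(1,3‑dithian‑2‑id‑2‑yl)octan‑1‑olate F6. This is C‑alkylated at −78 → −30 °C by iodide 13 (made from 12 with NaI in acetone and isolated this time) to give (3R)‑3‑{4‑[2‑((R)‑1‑hydroxyoctyl)‑1,3‑dithian‑2‑yl]butyl}‑6,8‑dimethoxyisochroman‑1‑one F7. Hydrolysis of the dithioacetal (MeI, CaCO3, aq MeCN) gives ketone 19, and step 7 follows.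

Most likely to fail, step 6 (reduction may stall at oxime 17, or the long acid exposure may erode C6′). The fallback sets out from 16 and comes back at 21, removing the nitro group oxidatively on a protected substrate. Alcohol 16 is silylated (TESOTf, 2,6‑lutidine, CH2Cl2, −78 °C) to (3R)‑6,8‑dimethoxy‑3‑[(6R)‑5‑nitro‑6‑(triethylsilyloxy)tridecyl]isochroman‑1‑one F8. KOt‑Bu (1.05 equiv, THF, −78 °C) gives the corresponding potassium nitronate F9, which can no longer undergo retro‑Henry cleavage. Dimethyldioxirane (acetone, −78 → 0 °C) oxidises its C=N bond to give (3R)‑6,8‑dimethoxy‑3‑[(6R)‑5‑oxo‑6‑(triethylsilyloxy)tridecyl]isochroman‑1‑one F10. Under the BCl3 conditions of step 7 the silyl ether and the 8‑O‑methyl group are both cleaved (through 20), giving 21.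

**Further compounds**
F1 | step 3 | (R)‑7‑chloro‑1‑(3,5‑dimethoxyphenyl)heptan‑2‑ol | COc1cc(C[C@H](O)CCCCCCl)cc(OC)c1
F2 | step 3 | (3R)‑3‑(5‑chloropentyl)‑6,8‑dimethoxyisochroman | ClCCCCC[C@@H]1Cc2cc(OC)cc(OC)c2CO1
F3 | step 5 | 2‑lithio‑1,3‑dithiane | [Li]C1SCCCS1
F4 | step 5 | 1‑(1,3‑dithian‑2‑yl)octan‑1‑one | CCCCCCCC(=O)C1SCCCS1
F5 | step 5 | (R)‑1‑(1,3‑dithian‑2‑yl)octan‑1‑ol | CCCCCCC[C@@H](O)C1SCCCS1
F6 | step 5 | dilithium (R)‑1‑(1,3‑dithian‑2‑id‑2‑yl)octan‑1‑olate | [Li+].[Li+].CCCCCCC[C@@H]([O-])[C-]1SCCCS1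
F7 | step 5 | (3R)‑3‑{4‑[2‑((R)‑1‑hydroxyoctyl)‑1,3‑dithian‑2‑yl]butyl}‑6,8‑dimethoxyisochroman‑1‑one | CCCCCCC[C@@H](O)C1(CCCC[C@@H]2Cc3cc(OC)cc(OC)c3C(=O)O2)SCCCS1
F8 | step 6 | (3R)‑6,8‑dimethoxy‑3‑[(6R)‑5‑nitro‑6‑(triethylsilyloxy)tridecyl]isochroman‑1‑one | CCCCCCC[C@@H](O[Si](CC)(CC)CC)C(CCCC[C@@H]1Cc2cc(OC)cc(OC)c2C(=O)O1)[N+](=O)[O-]
F9 | step 6 | potassium nitronate of F8 | [K+].CCCCCCC[C@@H](O[Si](CC)(CC)CC)C(CCCC[C@@H]1Cc2cc(OC)cc(OC)c2C(=O)O1)=[N+]([O-])[O-]
F10 | step 6 | (3R)‑6,8‑dimethoxy‑3‑[(6R)‑5‑oxo‑6‑(triethylsilyloxy)tridecyl]isochroman‑1‑one | CCCCCCC[C@@H](O[Si](CC)(CC)CC)C(=O)CCCC[C@@H]1Cc2cc(OC)cc(OC)c2C(=O)O1
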